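At early times the runs below follow X, the substrate that reacts with reagent G over catalyst J to give product L.

| flask | X | G | J | time |
|---|---|---|---|---|
| alpha | 120 mM | 132 mM | 2.40 mM |  |
| delta | 120 mM | 200 mM | 2.40 mM |  |
| theta | 120 mM | 132 mM | 3.60 mM |  |
| gamma | 60.0 mM | 132 mM | 2.40 mM |  |
| beta | 120 mM | 132 mM | 5.90 mM | 12 min |

| run | time / min | [X] / mM |
|---|---|---|
| alpha run | 0.43 | 115.8 |
| alpha run | 1.3 | 106.2 |
| alpha run | 2.5 | 86.5 |
| alpha run | 4.0 | 61.6 |
| alpha run | 5.7 | 39.7 |
| alpha run | 7.6 | 26.9 |
| alpha run | 9.7 | 17.4 |
| alpha run | 12 | 11.9 |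
| delta run | 0.43 | 115.0 |
| delta run | 1.3 | 101.4 |
| delta run | 2.5 | 70.2 |
| delta run | 4.0 | 34.0 |
| delta run | 5.7 | 14.6 |
| delta run | 7.6 | 5.1 |
| delta run | 9.7 | 2.2 |
| delta run | 12 | 0.9 |
| theta run | 0.43 | 114.2 |
| theta run | 1.3 | 101.1 |
| theta run | 2.5 | 78.7 |
| theta run | 4.0 | 53.1 |
| theta run | 5.7 | 35.4 |
| theta run | 7.6 | 22.5 |
| theta run | 9.7 | 15.9 |
| theta run | 12 | 11.5 |
| gamma run | 0.43 | 57.0 |
| gamma run | 1.3 | 52.9 |
| gamma run | 2.5 | 45.5 |
| gamma run | 4.0 | 36.8 |
| gamma run | 5.7 | 26.6 |
| gamma run | 7.6 | 18.6 |
| gamma run | 9.7 | 12.2 |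
| gamma run | 12 | 7.0 |

(scatter of a reading: 0.4 mM)

- Overall: X + G -> L, with J as catalyst.
- Constant volume, constant temperature.
- The analysis sees a species whether free or bound.
- An order is taken over about fifteen percent of the charge, up and down.

1. order of the initial rate in [X], near the charge of the alpha run, the rate being that where two percent of its X are L (one fixed amount of L, the same in the runs compared)
2. order of the initial rate in [G], near the charge of the alpha run, the rate being that where two percent of its X are L
3. X in the beta run at 12 min, as a share of the X charged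

Does the alpha run slow down as X falls? It does the opposite. X goes at 9.77 mM min⁻¹ up to 0.43 min, but at 16.4 mM min⁻¹ from 1.3 min to 2.5 min, which is faster by a factor of 1.68, although less X remains. So something made in the flask, presumably L, seems to add to the rate.

How much, then, does J still count at the end? In the alpha run 2.31 lifetimes of X have passed by 12 min, the lifetime count n being the natural logarithm of X charged over X left, so that one lifetime is a fall by the factor e, however long it takes. The theta run has 1.50 times the J of alpha and leads early, with X at 78.7 mM against 86.5 mM at 2.5 min. By 12 min, however, it has reached n = 2.35, a gain of 0.0400, and the scatter of one late reading in n is 0.0336.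

What does the beta run gain with 2.46 times the J of alpha? The reckoning here stretches the theta gain in proportion to the logarithm of J. That gives n = 2.39, and so 9.19 % of the X left at 12 min, a rough figure: the gain of 0.0400 it rests on stands beside a scatter of 0.0336 in one reading.

The forecast gives orders of 0.9 in X and 0.7 in G, and 8.2 % of X left in beta, on the ground that “late the two runs coincide, so L dominates”. Its share lies below the one reckoned here.

The simulation gives orders of 0.59 in X and 0.24 in G, both lower than the forecast, and 8.20 % of X left in beta, the share the forecast named.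

    J + X → JX (80.40 M⁻¹ min⁻¹)
    JX + G → Xo (506.4 M⁻¹ min⁻¹)
    Xo → L + J (5.742 min⁻¹)
    X + G + L → 2 L (48.06 M⁻² min⁻¹)
    2 J → 2 Jo (311.4 M⁻¹ min⁻¹)

That share means n = 2.50 in the beta run, above the 2.39 reckoned and 0.190 above alpha. The beta run without the path from X + G + L to 2 L (autocatalysis) has 50.7 % of its X left at 12 min, which is n = 0.679. Taking that path away therefore lowers n in the beta run by 1.82 from its 2.50, a share of 72.8 %.

The numbers in the tables stem from a simulated flask on assumed constants, and the scatter is random.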